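All constants were drawn at random within sensible limits, and the outcome is calculated.

The slow event in this flask comes after the coupling, in the target's drift to its isomer, which is slower than the reagent's use in the coupling.

    reagent in the reaction phase → decomposition product (k1 = 8.5 × 10⁻⁵ h⁻¹)
    reagent in the reaction phase ⇌ reagent in the second phase, rate k2*([reagent in the reaction phase] - [reagent in the second phase]/K2) per volume of the first phase (K2 = 0.89, k2 = 1.4 h⁻¹)
    substrate + reagent in the reaction phase → target (k3 = 15 M⁻¹ h⁻¹)
    target ⇌ isomer of the product (K4 = 4.2, k4 = 0.015 h⁻¹)
    substrate ⇌ dormant form (K5 = 10, k5 = 0.069 h⁻¹)

substrate 0.019 M; reagent in the second phase 3.00 equiv; time 2.5 d; volume of the second phase over the first 0.50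

- in the second phase: reagent in the second phase; everything else is in the first
- charges count per volume of the first phase; a concentration in a rate is the amount of a species over the volume of its own phase; every rate counts per litre of the first phase
- run time (flask): 2.5 d

- west: doubling the amount of reagent in the second phase, all else as stated
- east: doubling the transfer coefficient of step 2, all else as stated

- how much target there is at 2.5 d, in percent of the substrate charged
- the change that raises the amount of target at 2.5 d, in percent of the substrate charged most ("none" if none brings more than 2 percentage points) (west / east / none)
- amount of target at 2.5 d, in percent of the substrate charged, after east

We first ask which constants must be known well. The reagent's decomposition has a half-life of 340 d against a run of 2.5 d, so an error there hardly shows. The reagent balances between the phases with a half-life of 0.152 h. With 0.5 of the substrate consumed, that balance gives c(reagent in the reaction phase) = 0.0329 M, so the pseudo-first-order coupling has a half-life of 1.41 h, and the transfer is faster and matters little. The coupling constant acts through the dormant form: we reckon the substrate diverted at 12.3 % of the charge and the part still dormant at 2.5 d at 8.11 % of the charge, and in this reckoning a doubled coupling constant lowers that to 4.32 %.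

Next comes the isomerisation. We take as zero of the scale the equilibrium share of target in target plus isomer, 19.2 %. The excess above it decays with the relaxation constant, forward plus back, 0.0186 h⁻¹, and 32.8 % of the excess survives the run. Doubling the isomerisation constant at fixed equilibrium would cut that to 10.8 %, a loss of 16 percentage points, so this constant must be known well. By this reckoning the pair holds 45.7 % target, and we commit to y = 42.0 %. East leaves this reckoning unchanged, and west gains 1.9 points against the bar of 2 points, so we answer none.

The forecast gives 43 % (40 % to 46 %), above our figure, with 43.3 % after east and none as the best change, holding that “isomerisation rather than coupling sets the 2.5 d yield”.

The simulation gives 43.0 %, 43.2 % after east and none, with west worth 1.4 points and east 0.13 points. For this flask read at 2.05 d or 3.06 d instead, y has moved 5 points, which lies outside the forecast's range. At 2.5 d the flask holds 47.6 % target in the pair, against our 45.7 %. For the flask read at 15 h, the same constant leaves 75.7 % of the excess, and the reckoning gives 71.5 %. That flask held 72.3 % target.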